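**Plan**
- Retrosynthesis cuts the six O–methyl bonds first, then the C5–vinyl bond of ring A (Heck disconnection to an aryl chloride and 3,5-dimethoxystyrene), then C2–H (traced back to a C2–B bond).
- The central cut removes both aryl–carbon bonds of the dihydrofuran at once, C2–ring C and C3–ring D. This leaves a benzofuran-2-yl borate that already carries ring C on boron, and the triflate of ring D.
- Feature used: C2 and C3 of the dihydrofuran fused to ring A each bear one aryl group (catechol ring C on C2, resorcinol ring D on C3) on opposite faces. This is the pattern of an anti 1,2-diarylation across the C2=C3 bond of a benzofuran.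
- Forward: no ring is built. 5-Chlorobenzofuran supplies ring A and the furan; it is lithiated, turned into the borate, dearomatised in a three-component coupling, protodeboronated, styrylated at C5 and demethylated.
- Stereochemistry: C3 comes from face selection by the chiral palladium catalyst, C2 from the anti course of the boron-to-carbon shift and a retentive C–B to C–H exchange, and the E-alkene from the Heck reaction.

Key step: step 3

Assumption: the sense of induction of the ferrocenyl bisphosphine on a benzofuranyl borate cannot be predicted with confidence, so the route is written for the (Sp,Sp),(R,R) ligand and would use its mirror image if the first coupling shows the opposite sense.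

**Step 1**
Reactants: 1 3,5-dimethoxyphenol
Product: 2 3,5-dimethoxyphenyl trifluoromethanesulfonate
Conditions: Tf2O (1.1 equiv), pyridine (2 equiv), CH2Cl2, 0 °C → rt
Reagents that add atoms: trifluoromethanesulfonic anhydride, O=S(=O)(OS(=O)(=O)C(F)(F)F)C(F)(F)F
Why: O-sulfonylation of a phenol with triflic anhydride and pyridine is a standard triflate synthesis, and the electron-rich ring is not attacked at this temperature.

**Step 2**
Reactants: 3 5-chlorobenzofuran; 4 2-(3,4-dimethoxyphenyl)-4,4,5,5-tetramethyl-1,3,2-dioxaborolane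
Product: 6 lithium (5-chlorobenzofuran-2-yl)(3,4-dimethoxyphenyl)(pinacolato)borate, via (5-chlorobenzofuran-2-yl)lithium 5 (not isolated)
Conditions: n-BuLi (1.0 equiv), THF, −78 °C; then 4, −78 °C → rt; volatiles removed in vacuo under argon, solid used crude
Reagents that add atoms: n-butyllithium, [Li]CCCC
Why: C–H lithiation at C2, the most acidic position of benzofuran, followed by addition of the heteroaryllithium to the boronic ester (boron ate complex formation) should be clean at −78 °C, where the aryl chloride neither exchanges nor directs, and no lithium halide is formed that could later slow the palladium step.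

**Step 3**
Reactants: 6 lithium (5-chlorobenzofuran-2-yl)(3,4-dimethoxyphenyl)(pinacolato)borate; 2 3,5-dimethoxyphenyl trifluoromethanesulfonate
Product: 7 2-[(2S,3S)-5-chloro-2-(3,4-dimethoxyphenyl)-3-(3,5-dimethoxyphenyl)-2,3-dihydro-1-benzofuran-2-yl]-4,4,5,5-tetramethyl-1,3,2-dioxaborolane
Conditions: Pd(OAc)2 (2 mol %), (Sp,Sp)-1,1'-bis[bis(4-methoxy-3,5-dimethylphenyl)phosphino]-2,2'-bis[(R)-(dimethylamino)(phenyl)methyl]ferrocene (2.4 mol %), THF, 60 °C
Reagents that add atoms: none
Why: Proposed new method: zerovalent palladium carrying the chiral ferrocenyl bisphosphine inserts into the C–O bond of triflate 2, and the cationic aryl palladium species so formed binds the electron-rich C2=C3 bond of borate 6 at C3, which provokes a 1,2-shift of the 3,4-dimethoxyphenyl group from boron to C2 on the face away from the metal; C–C reductive elimination then puts the 3,5-dimethoxyphenyl group on C3 with retention, so that the two aryl groups are trans and boron lies cis to the C3 aryl group. The closest known reaction type is the palladium-catalysed conjunctive cross-coupling of alkenyl boron ate complexes with aryl triflates, together with the electrophile-triggered dearomative 1,2-migration of indol-2-yl borates, and the extension to a benzofuran-2-yl borate with an aryl palladium electrophile is the untested part. No ring is closed, since the furan ring is only dearomatised while two exocyclic C–aryl bonds form. C3 is controlled by the catalyst, whose ligand decides which face of the C2=C3 bond palladium occupies, and C2 follows from the mechanism, because the migrating group must arrive anti to the metal. The step needs the metallate shift to win over direct boron-to-palladium transmetalation (plain biaryl coupling) and over β-hydride loss: the wide-bite-angle ligand, the weakly coordinating triflate and the halide-free borate favour the shift, and once it has occurred C2 bears no hydrogen, so the C3-bound palladium can only eliminate reductively. The C5 chloride should stay intact because oxidative addition to the aryl triflate is far faster with this catalyst.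

**Step 4**
Reactants: 7 2-[(2S,3S)-5-chloro-2-(3,4-dimethoxyphenyl)-3-(3,5-dimethoxyphenyl)-2,3-dihydro-1-benzofuran-2-yl]-4,4,5,5-tetramethyl-1,3,2-dioxaborolane
Product: 8 (2S,3S)-5-chloro-2-(3,4-dimethoxyphenyl)-3-(3,5-dimethoxyphenyl)-2,3-dihydro-1-benzofuran
Conditions: CsF (1.5 equiv), H2O (1.1 equiv), 1,4-dioxane, 45 °C
Reagents that add atoms: none
Why: Fluoride-promoted protodeboronation of a tertiary benzylic pinacol boronate should proceed by front-side protonation of the fluoride-activated C–B bond by water, so C2 keeps its configuration, the hydrogen ends up cis to the C3 aryl group (trans-diaryl) and C3 is not touched.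

**Step 5**
Reactants: 8 (2S,3S)-5-chloro-2-(3,4-dimethoxyphenyl)-3-(3,5-dimethoxyphenyl)-2,3-dihydro-1-benzofuran; 9 3,5-dimethoxystyrene
Product: 10 (2S,3S)-2-(3,4-dimethoxyphenyl)-3-(3,5-dimethoxyphenyl)-5-[(E)-2-(3,5-dimethoxyphenyl)ethenyl]-2,3-dihydro-1-benzofuran
Conditions: Pd2(dba)3 (1.5 mol %), P(t-Bu)3 (6 mol %), Cy2NMe (1.2 equiv), 1,4-dioxane, 110 °C
Reagents that add atoms: none
Why: The Mizoroki–Heck reaction of unactivated aryl chlorides with styrenes is established under bulky, electron-rich trialkylphosphine catalysis; syn carbopalladation and syn β-hydride elimination give the E-stilbene, and the tertiary amine base is too weak to disturb the two benzylic stereocentres.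

**Step 6**
Reactants: 10 (2S,3S)-2-(3,4-dimethoxyphenyl)-3-(3,5-dimethoxyphenyl)-5-[(E)-2-(3,5-dimethoxyphenyl)ethenyl]-2,3-dihydro-1-benzofuran
Product: 11 5-[(E)-2-[(2S,3S)-2-(3,4-dihydroxyphenyl)-3-(3,5-dihydroxyphenyl)-2,3-dihydro-1-benzofuran-5-yl]ethenyl]benzene-1,3-diol
Conditions: BBr3 (12 equiv), CH2Cl2, −78 °C → 0 °C; then H2O; product handled under argon
Reagents that add atoms: none
Why: BBr3 cleaves aryl methyl ethers by bromide attack on the methyl group of the boron-complexed ether, and any reversible ionisation of the benzylic C2–O bond should re-close to the more stable trans ring while C3 stays fixed.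

**Compound list**
1 | 3,5-dimethoxyphenol | COc1cc(O)cc(OC)c1 | starting material
2 | 3,5-dimethoxyphenyl trifluoromethanesulfonate | COc1cc(OS(=O)(=O)C(F)(F)F)cc(OC)c1 | intermediate
3 | 5-chlorobenzofuran | Clc1ccc2occc2c1 | starting material
4 | 2-(3,4-dimethoxyphenyl)-4,4,5,5-tetramethyl-1,3,2-dioxaborolane | COc1ccc(B2OC(C)(C)C(C)(C)O2)cc1OC | starting material
5 | (5-chlorobenzofuran-2-yl)lithium | [Li]c1cc2cc(Cl)ccc2o1 | intermediate (not isolated)
6 | lithium (5-chlorobenzofuran-2-yl)(3,4-dimethoxyphenyl)(pinacolato)borate | [Li+].COc1ccc([B-]2(c3cc4cc(Cl)ccc4o3)OC(C)(C)C(C)(C)O2)cc1OC | intermediate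
7 | 2-[(2S,3S)-5-chloro-2-(3,4-dimethoxyphenyl)-3-(3,5-dimethoxyphenyl)-2,3-dihydro-1-benzofuran-2-yl]-4,4,5,5-tetramethyl-1,3,2-dioxaborolane | Clc1ccc2c(c1)[C@H](c1cc(OC)cc(OC)c1)[C@@](B1OC(C)(C)C(C)(C)O1)(c1ccc(OC)c(OC)c1)O2 | intermediate
8 | (2S,3S)-5-chloro-2-(3,4-dimethoxyphenyl)-3-(3,5-dimethoxyphenyl)-2,3-dihydro-1-benzofuran | Clc1ccc2c(c1)[C@H](c1cc(OC)cc(OC)c1)[C@@H](c1ccc(OC)c(OC)c1)O2 | intermediate
9 | 3,5-dimethoxystyrene | C=Cc1cc(OC)cc(OC)c1 | starting material
10 | (2S,3S)-2-(3,4-dimethoxyphenyl)-3-(3,5-dimethoxyphenyl)-5-[(E)-2-(3,5-dimethoxyphenyl)ethenyl]-2,3-dihydro-1-benzofuran | COc1cc(OC)cc(/C=C/c2ccc3c(c2)[C@H](c2cc(OC)cc(OC)c2)[C@@H](c2ccc(OC)c(OC)c2)O3)c1 | intermediate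
11 | 5-[(E)-2-[(2S,3S)-2-(3,4-dihydroxyphenyl)-3-(3,5-dihydroxyphenyl)-2,3-dihydro-1-benzofuran-5-yl]ethenyl]benzene-1,3-diol | Oc1cc(O)cc(/C=C/c2ccc3c(c2)[C@H](c2cc(O)cc(O)c2)[C@@H](c2ccc(O)c(O)c2)O3)c1 | target

**Step count**
Total: 6 steps. Longest linear sequence: 5 steps (steps 2 to 6, from 5-chlorobenzofuran); step 1 is a one-step side branch.

**Steps most likely to fail**

Step 3. The risks are direct transfer of an aryl group from boron to palladium (biaryl coupling without dearomatisation), too little reactivity of the benzofuran C3 towards the aryl palladium species, or weak face selection.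

Fallback, from 3 back to 8: the two aryl groups are installed one after the other by established cross-couplings and the C2=C3 bond is reduced afterwards.
- Lithio compound 5, made from 3 as in step 2, is quenched with iodine to give 5-chloro-2-iodobenzofuran F1.
- Suzuki–Miyaura coupling of F1 with boronate 4 (Pd(PPh3)4, K2CO3, dioxane/H2O, 80 °C; the aryl chloride is inert) gives 5-chloro-2-(3,4-dimethoxyphenyl)benzofuran F2.
- NBS (1.0 equiv, DMF, 0 °C) brominates the most nucleophilic position, C3, to give 3-bromo-5-chloro-2-(3,4-dimethoxyphenyl)benzofuran F3.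
- A second Suzuki–Miyaura coupling with 3,5-dimethoxyphenylboronic acid gives 5-chloro-2-(3,4-dimethoxyphenyl)-3-(3,5-dimethoxyphenyl)benzofuran F4.
- Ionic hydrogenation (Et3SiH, CF3CO2H, CH2Cl2) protonates C3 and delivers hydride to the C2 oxocarbenium ion anti to the C3 aryl group. This should give mainly racemic cis-5-chloro-2-(3,4-dimethoxyphenyl)-3-(3,5-dimethoxyphenyl)-2,3-dihydro-1-benzofuran F5.
- BF3·OEt2 in CH2Cl2 then equilibrates C2 through reversible opening of the benzylic C–O bond to racemic trans-5-chloro-2-(3,4-dimethoxyphenyl)-3-(3,5-dimethoxyphenyl)-2,3-dihydro-1-benzofuran F6.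
- Preparative chromatography on a chiral stationary phase separates the (2S,3S) enantiomer, which is 8.

Step 4. The risks are slow protonolysis of the hindered, α-oxygenated tertiary C–B bond, or leakage of configuration at C2 during the C–B to C–H exchange.

Fallback, from 7 back to 8: the configuration at C2 is no longer entrusted to the protodeboronation but set thermodynamically.
- Boronate 7 is protodeboronated under forcing conditions (TBAF·3H2O, THF, 60 °C), which are expected to give 8 together with its C2 epimer, (2R,3S)-5-chloro-2-(3,4-dimethoxyphenyl)-3-(3,5-dimethoxyphenyl)-2,3-dihydro-1-benzofuran F7.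
- The mixture is treated with BF3·OEt2 in CH2Cl2 at −20 °C. Reversible ionisation of the C2–O bond, which is benzylic to the 3,4-dimethoxyphenyl ring, should funnel F7 into the more stable trans isomer 8 while C3 is untouched.

Step 6. The risks are acid-promoted reactions of the stilbene double bond (hydrobromination, cationic cyclisation or oligomerisation), opening of the benzylic ether during six-fold ether cleavage, or incomplete demethylation.

Fallback, from 8 back to 11: the methyl ethers are removed before the alkene exists and the phenols are carried as acetates.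
- BBr3 in CH2Cl2 converts 8 into 4-[(2S,3S)-5-chloro-3-(3,5-dihydroxyphenyl)-2,3-dihydro-1-benzofuran-2-yl]benzene-1,2-diol F8.
- Ac2O and pyridine give the tetraacetate of that tetraphenol, (2S,3S)-5-chloro-2-(3,4-diacetoxyphenyl)-3-(3,5-diacetoxyphenyl)-2,3-dihydro-1-benzofuran F9.
- A Mizoroki–Heck reaction of F9 with 3,5-diacetoxystyrene under the conditions of step 5 gives the hexaacetate of the target, (2S,3S)-2-(3,4-diacetoxyphenyl)-3-(3,5-diacetoxyphenyl)-5-[(E)-2-(3,5-diacetoxyphenyl)ethenyl]-2,3-dihydro-1-benzofuran F10.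
- Methanolysis (catalytic K2CO3, MeOH, 0 °C, argon, then mild acidification) releases 11 without any strong acid meeting the stilbene.

**Further compounds**
F1 | step 3 | 5-chloro-2-iodobenzofuran | Clc1ccc2oc(I)cc2c1
F2 | step 3 | 5-chloro-2-(3,4-dimethoxyphenyl)benzofuran | COc1ccc(-c2cc3cc(Cl)ccc3o2)cc1OC
F3 | step 3 | 3-bromo-5-chloro-2-(3,4-dimethoxyphenyl)benzofuran | COc1ccc(-c2oc3ccc(Cl)cc3c2Br)cc1OC
F4 | step 3 | 5-chloro-2-(3,4-dimethoxyphenyl)-3-(3,5-dimethoxyphenyl)benzofuran | COc1cc(OC)cc(-c2c(-c3ccc(OC)c(OC)c3)oc3ccc(Cl)cc23)c1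
F5 | step 3 | racemic cis-5-chloro-2-(3,4-dimethoxyphenyl)-3-(3,5-dimethoxyphenyl)-2,3-dihydro-1-benzofuran, (2R,3S) and (2S,3R) | Clc1ccc2c(c1)[C@H](c1cc(OC)cc(OC)c1)[C@H](c1ccc(OC)c(OC)c1)O2.Clc1ccc2c(c1)[C@@H](c1cc(OC)cc(OC)c1)[C@@H](c1ccc(OC)c(OC)c1)O2
F6 | step 3 | racemic trans-5-chloro-2-(3,4-dimethoxyphenyl)-3-(3,5-dimethoxyphenyl)-2,3-dihydro-1-benzofuran, (2S,3S) and (2R,3R) | Clc1ccc2c(c1)[C@H](c1cc(OC)cc(OC)c1)[C@@H](c1ccc(OC)c(OC)c1)O2.Clc1ccc2c(c1)[C@@H](c1cc(OC)cc(OC)c1)[C@H](c1ccc(OC)c(OC)c1)O2
F7 | step 4 | (2R,3S)-5-chloro-2-(3,4-dimethoxyphenyl)-3-(3,5-dimethoxyphenyl)-2,3-dihydro-1-benzofuran | Clc1ccc2c(c1)[C@H](c1cc(OC)cc(OC)c1)[C@H](c1ccc(OC)c(OC)c1)O2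
F8 | step 6 | 4-[(2S,3S)-5-chloro-3-(3,5-dihydroxyphenyl)-2,3-dihydro-1-benzofuran-2-yl]benzene-1,2-diol | Clc1ccc2c(c1)[C@H](c1cc(O)cc(O)c1)[C@@H](c1ccc(O)c(O)c1)O2
F9 | step 6 | (2S,3S)-5-chloro-2-(3,4-diacetoxyphenyl)-3-(3,5-diacetoxyphenyl)-2,3-dihydro-1-benzofuran | Clc1ccc2c(c1)[C@H](c1cc(OC(C)=O)cc(OC(C)=O)c1)[C@@H](c1ccc(OC(C)=O)c(OC(C)=O)c1)O2
F10 | step 6 | (2S,3S)-2-(3,4-diacetoxyphenyl)-3-(3,5-diacetoxyphenyl)-5-[(E)-2-(3,5-diacetoxyphenyl)ethenyl]-2,3-dihydro-1-benzofuran | CC(=O)Oc1cc(OC(C)=O)cc(/C=C/c2ccc3c(c2)[C@H](c2cc(OC(C)=O)cc(OC(C)=O)c2)[C@@H](c2ccc(OC(C)=O)c(OC(C)=O)c2)O3)c1
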